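## Retrosynthetic overview

1. Last operation: the C8 aldehyde is unmasked and an allylboronate held inside a six-membered "template" lactone (O5–C12) adds through C7. This closes the ten-membered carbocycle (C7–C8); the new C8 oxygen then takes over the acyl group, giving the five-membered lactone and free C5–OH. Two rings and C7/C8 are set at once.
2. The template lactone comes from ring-closing metathesis of a C5–O 2-(bromomethyl)acrylate with the C6 vinyl group. It masks O5, so only O6 is swapped from PMB to methacrylate; Br is then exchanged for Bpin.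
3. C4–C5 is made by a chelation-controlled vinylogous Mukaiyama aldol between a furanone dienol silane and (S)-2-(PMB-oxy)but-3-enal; C6 controls C5 and C4.
4. The furanone comes from (S)-lactic acid (Seebach alkylation sets C10; alkynylation; gold cyclization). The aldehyde comes from 2-vinyloxirane by Trost etherification.
5. Ring order: furanone, then six-membered template lactone, then carbocycle and five-membered lactone together (the template ring opens).

Numbering used: C10 = quaternary O-bearing carbon, C1 = ketone, C2=C3 = furanone alkene, C4 (bears methyl C15), C5 (OH), C6 (O-methacrylate), C7, C8 (lactone O), C9 (CH2), C11/C12/C13 = lactone alpha-carbon, carbonyl and exo-methylene. The target is 4S,5S,6S,7R,8S,10R, with all chain substituents C4–C8 syn in the zigzag drawing.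

Assumption: the (R,R)-DACH-phenyl Trost ligand is taken to give (S)-15 in step 7; if the sense is opposite, the (S,S)-ligand is used and nothing else changes.

## Route

Step 1
Reactants: 1 (S)-lactic acid + 2 pivalaldehyde
Product: 3 (2S,5S)-2-tert-butyl-5-methyl-1,3-dioxolan-4-one
Conditions: TsOH·H2O (cat.), H2SO4 (cat.), pentane, reflux, Dean–Stark; crystallise from pentane, −78 °C
Reagents that add atoms: none
Why: Acid-catalysed acetalization (Seebach dioxolanone formation) with water removal gives mainly the cis acetal, which crystallises pure; the lactic acid centre is untouched and the acetal centre is set cis to methyl under thermodynamic control.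

Step 2
Reactants: 3 (2S,5S)-2-tert-butyl-5-methyl-1,3-dioxolan-4-one
Product: 5 (2S,5R)-5-allyl-2-tert-butyl-5-methyl-1,3-dioxolan-4-one, via lithium enolate 4 (not isolated)
Conditions: LiN(i-Pr)2, THF, −78 °C; allyl bromide, −78 → −30 °C
Reagents that add atoms: allyl bromide (C=CCBr)
Why: Seebach self-regeneration of stereocentres: the planar lithium enolate is alkylated anti to the tert-butyl group, giving the (5R) quaternary centre that becomes C10 (R) of the target.

Step 3
Reactants: 5 (2S,5R)-5-allyl-2-tert-butyl-5-methyl-1,3-dioxolan-4-one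
Product: 7 (2S,5R)-2-tert-butyl-5-(2,2-dimethoxyethyl)-5-methyl-1,3-dioxolan-4-one, via aldehyde 6 (not isolated)
Conditions: O3, CH2Cl2, −78 °C; PPh3, −78 °C → rt; then HC(OMe)3, MeOH, PPTS (cat.), rt
Reagents that add atoms: trimethyl orthoformate (COC(OC)OC) and methanol (CO) for the two methoxy groups; ozone ([O-][O+]=O) for the oxygen of intermediate 6
Why: Ozonolysis of the only alkene with reductive work-up gives the aldehyde, which is converted at once into its dimethyl acetal by acid-catalysed acetalization; the acylal-type dioxolanone tolerates PPTS and no stereocentre is involved.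

Step 4
Reactants: 7 (2S,5R)-2-tert-butyl-5-(2,2-dimethoxyethyl)-5-methyl-1,3-dioxolan-4-one
Product: 9 (R)-3-hydroxy-1,1-dimethoxy-3-methyloct-5-yn-4-one, via lithium hemiketal alkoxide 8 (not isolated)
Conditions: 1-butyne, n-BuLi, THF, −78 °C; add 7, −78 °C; sat. aq. NH4Cl, −78 °C → rt
Reagents that add atoms: 1-butyne (CCC#C)
Why: Lithium acetylide addition to the lactone-type carbonyl stops at the tetrahedral alkoxide at −78 °C (as in acetylide additions to lactones); on protonation it collapses to the alpha'-hydroxy ynone and pivalaldehyde, and C10 is not involved.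

Step 5
Reactants: 9 (R)-3-hydroxy-1,1-dimethoxy-3-methyloct-5-yn-4-one
Product: 10 (R)-2-(2,2-dimethoxyethyl)-5-ethyl-2-methylfuran-3(2H)-one
Conditions: Ph3PAuCl (2 mol %), AgOTf (2 mol %), toluene, rt
Reagents that add atoms: none
Why: Gold-catalysed 5-endo-dig cycloisomerization (intramolecular oxa-Michael addition of the tertiary alcohol to the activated ynone) gives the 3(2H)-furanone without touching C10 or the acetal.

Step 6
Reactants: 10 (R)-2-(2,2-dimethoxyethyl)-5-ethyl-2-methylfuran-3(2H)-one
Product: 12 {[(2R,5Z)-2-(2,2-dimethoxyethyl)-5-ethylidene-2-methyl-2,5-dihydrofuran-3-yl]oxy}trimethylsilane, via lithium dienolate 11 (not isolated)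
Conditions: LiN(i-Pr)2, THF, −78 °C; Me3SiCl, Et3N, −78 → 0 °C; pentane, filter, concentrate; used crude
Reagents that add atoms: chlorotrimethylsilane (C[Si](C)(C)Cl)
Why: Kinetic gamma-deprotonation of the vinylogous ester (the ethyl CH2 is the only acidic site) and O-silylation give the silyl dienol ether for a vinylogous Mukaiyama aldol; the ethylidene geometry (Z expected) does not fix the later stereochemistry.

Step 7
Reactants: 13 2-vinyloxirane (racemic) + 14 4-methoxybenzyl alcohol
Product: 15 (S)-2-[(4-methoxybenzyl)oxy]but-3-en-1-ol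
Conditions: Pd2(dba)3·CHCl3 (1 mol %), (R,R)-DACH-phenyl Trost ligand (3 mol %), Et3B (1 mol %), CH2Cl2, rt
Reagents that add atoms: none
Why: Trost dynamic kinetic asymmetric allylic etherification: both epoxide enantiomers give one equilibrating pi-allyl palladium alkoxide and the boron-bound alcohol is delivered to the internal carbon in the chiral pocket, setting the (S) centre that becomes C6.

Step 8
Reactants: 15 (S)-2-[(4-methoxybenzyl)oxy]but-3-en-1-ol
Product: 16 (S)-2-[(4-methoxybenzyl)oxy]but-3-enal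
Conditions: Dess–Martin periodinane, NaHCO3, CH2Cl2, 0 °C; filter, use at once
Reagents that add atoms: none
Why: Dess–Martin oxidation under buffered, base-free conditions gives the alpha-alkoxy beta,gamma-unsaturated aldehyde without epimerization or alkene migration.

Step 9
Reactants: 12 silyl dienol ether + 16 (S)-2-[(4-methoxybenzyl)oxy]but-3-enal
Product: 18 (2R)-2-(2,2-dimethoxyethyl)-5-{(2S,3S,4S)-3-hydroxy-4-[(4-methoxybenzyl)oxy]hex-5-en-2-yl}-2-methylfuran-3(2H)-one, via silyl ether 17 (not isolated)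
Conditions: MgBr2·OEt2 (3 equiv), CH2Cl2, −78 → −40 °C; then citric acid, MeOH, 0 °C
Reagents that add atoms: none
Why: Chelation-controlled vinylogous Mukaiyama aldol: magnesium bridges the aldehyde and PMB-ether oxygens and the dienol silane attacks through its gamma-carbon anti to the vinyl group of the chelate (5,6-syn, 5S), in an open antiperiplanar transition state with the methyl turned away from the chelate ring (4,5-syn, 4S); C10 is remote and only carried along.

Step 10
Reactants: 18 aldol adduct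
Product: 19 (2S,3S,4S)-2-[(5R)-5-(2,2-dimethoxyethyl)-5-methyl-4-oxo-4,5-dihydrofuran-2-yl]-4-[(4-methoxybenzyl)oxy]hex-5-en-3-yl 2-(bromomethyl)acrylate
Conditions: 2-(bromomethyl)acrylic acid, (COCl)2, DMF (cat.), CH2Cl2, 0 °C → rt, evaporate; then 18, pyridine, CH2Cl2, −20 °C
Reagents that add atoms: 2-(bromomethyl)acrylic acid (OC(=O)C(=C)CBr)
Why: Esterification of the secondary alcohol with the acid chloride and pyridine (O-acylation outruns N-alkylation by the allylic bromide at −20 °C) attaches C11–C13 to O5 with retention at C5.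

Step 11
Reactants: 19 acrylate ester
Product: 20 (5S,6S)-3-(bromomethyl)-6-{(1S)-1-[(5R)-5-(2,2-dimethoxyethyl)-5-methyl-4-oxo-4,5-dihydrofuran-2-yl]ethyl}-5-[(4-methoxybenzyl)oxy]-5,6-dihydro-2H-pyran-2-one
Conditions: second-generation Grubbs catalyst (5 mol %), toluene (5 mM), 80 °C
Reagents that add atoms: none
Why: Ring-closing metathesis between the C6 vinyl group and the 1,1-disubstituted acrylate closes the six-membered unsaturated lactone with loss of ethylene, fixing the C7=C11 geometry and masking O5; the push–pull furanone alkene does not take part.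

Step 12
Reactants: 20 PMB-protected template lactone
Product: 21 (5S,6S)-3-(bromomethyl)-6-{(1S)-1-[(5R)-5-(2,2-dimethoxyethyl)-5-methyl-4-oxo-4,5-dihydrofuran-2-yl]ethyl}-5-hydroxy-5,6-dihydro-2H-pyran-2-one
Conditions: DDQ, CH2Cl2/pH 7 buffer (10:1), 0 °C → rt
Reagents that add atoms: none
Why: Oxidative PMB-ether cleavage by DDQ frees only O6 because O5 is held in the lactone; no stereocentre is touched.

Step 13
Reactants: 21 bromo alcohol
Product: 22 (5S,6S)-6-{(1S)-1-[(5R)-5-(2,2-dimethoxyethyl)-5-methyl-4-oxo-4,5-dihydrofuran-2-yl]ethyl}-5-hydroxy-3-[(4,4,5,5-tetramethyl-1,3,2-dioxaborolan-2-yl)methyl]-5,6-dihydro-2H-pyran-2-one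
Conditions: B2pin2 (1.2 equiv), Pd2(dba)3 (2.5 mol %), THF, 60 °C
Reagents that add atoms: bis(pinacolato)diboron (CC1(C)OB(OC1(C)C)B1OC(C)(C)C(C)(C)O1)
Why: Palladium-catalysed Miyaura-type borylation of the allylic bromide via a pi-allyl palladium intermediate puts boron on the primary terminus (conjugated 2-alkoxycarbonyl allylboronate); it is run while C6 carries a free hydroxyl so that no acyloxy leaving group sits next to the allyl metal.

Step 14
Reactants: 22 allylboronate alcohol
Product: 23 the 5-O-methacrylate of 22 (methacryloyloxy on the ring carbon next to the alkene CH)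
Conditions: methacrylic anhydride, Et3N, DMAP (cat.), CH2Cl2, 0 °C
Reagents that add atoms: methacrylic anhydride (CC(=C)C(=O)OC(=O)C(C)=C)
Why: DMAP-catalysed acylation of the only free hydroxyl (C6) proceeds with retention; the covalent allylboronate is inert here and, unlike an allyl zinc or chromium species, cannot expel the new allylic ester.

Step 15
Reactants: 23 allylboronate methacrylate acetal
Product: 27 target (4S,5S,6S,7R,8S,10R)-5-hydroxy-6-methacryloyloxy-1-oxo-3,10-epoxygermacra-2,11(13)-dien-12,8-olide, via aldehyde 24 (not isolated), via bridged borate 25 (not isolated), via bridged hydroxy lactone 26 (not isolated)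
Conditions: Sc(OTf)3 (20 mol %), MeCN/H2O (50:1), 5 mM, rt → 40 °C
Reagents that add atoms: water (O)
Why: Proposed new method: Sc(OTf)3 in wet MeCN hydrolyses the dimethyl acetal and then catalyses a Hall-type allylboration of the freed aldehyde by the lactone-embedded 2-alkoxycarbonyl allylboronate through a chair Zimmerman–Traxler transition state (C7 is attacked on the face cis to the C5 tether, the only face the six-atom tether reaches from its pseudo-axial position; tether carbon C9 equatorial and anti to C11; aldehyde oxygen on the boron side), which closes the ten-membered carbocycle and sets 7R and 8S, after which the C8 oxygen attacks the neighbouring six-membered lactone carbonyl to give the more stable five-membered lactone and release C5–OH; the closest known reactions are the Lewis acid-catalysed allylboration–lactonization of 2-alkoxycarbonyl allylboronates with aldehydes and delta-to-gamma translactonization.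

## Compound list

1 | (S)-lactic acid | C[C@H](O)C(=O)O | starting material
2 | pivalaldehyde | CC(C)(C)C=O | starting material
3 | (2S,5S)-2-tert-butyl-5-methyl-1,3-dioxolan-4-one (cis) | C[C@@H]1O[C@H](C(C)(C)C)OC1=O | intermediate
4 | lithium enolate of 3 (acetal carbon S) | CC1=C(O[Li])O[C@@H](C(C)(C)C)O1 | intermediate
5 | (2S,5R)-5-allyl-2-tert-butyl-5-methyl-1,3-dioxolan-4-one | C[C@]1(CC=C)O[C@H](C(C)(C)C)OC1=O | intermediate
6 | 2-[(2S,4R)-2-tert-butyl-4-methyl-5-oxo-1,3-dioxolan-4-yl]acetaldehyde | C[C@]1(CC=O)O[C@H](C(C)(C)C)OC1=O | intermediate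
7 | (2S,5R)-2-tert-butyl-5-(2,2-dimethoxyethyl)-5-methyl-1,3-dioxolan-4-one | C[C@]1(CC(OC)OC)O[C@H](C(C)(C)C)OC1=O | intermediate
8 | lithium alkoxide of the but-1-ynyl hemiketal adduct of 7 (new hemiketal centre undefined) | C[C@]1(CC(OC)OC)O[C@H](C(C)(C)C)OC1(O[Li])C#CCC | intermediate
9 | (R)-3-hydroxy-1,1-dimethoxy-3-methyloct-5-yn-4-one | CCC#CC(=O)[C@](C)(O)CC(OC)OC | intermediate
10 | (R)-2-(2,2-dimethoxyethyl)-5-ethyl-2-methylfuran-3(2H)-one | CCC1=CC(=O)[C@@](C)(CC(OC)OC)O1 | intermediate
11 | lithium (2R,5Z)-2-(2,2-dimethoxyethyl)-5-ethylidene-2-methyl-2,5-dihydrofuran-3-olate | C/C=C1/C=C(O[Li])[C@@](C)(CC(OC)OC)O1 | intermediate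
12 | {[(2R,5Z)-2-(2,2-dimethoxyethyl)-5-ethylidene-2-methyl-2,5-dihydrofuran-3-yl]oxy}trimethylsilane | C/C=C1/C=C(O[Si](C)(C)C)[C@@](C)(CC(OC)OC)O1 | intermediate
13 | 2-vinyloxirane (racemic) | C=CC1CO1 | starting material
14 | 4-methoxybenzyl alcohol | COc1ccc(CO)cc1 | starting material
15 | (S)-2-[(4-methoxybenzyl)oxy]but-3-en-1-ol | C=C[C@@H](CO)OCc1ccc(OC)cc1 | intermediate
16 | (S)-2-[(4-methoxybenzyl)oxy]but-3-enal | C=C[C@@H](C=O)OCc1ccc(OC)cc1 | intermediate
17 | trimethylsilyl ether of 18 at the new carbinol | C=C[C@H](OCc1ccc(OC)cc1)[C@@H](O[Si](C)(C)C)[C@H](C)C1=CC(=O)[C@@](C)(CC(OC)OC)O1 | intermediate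
18 | (2R)-2-(2,2-dimethoxyethyl)-5-{(2S,3S,4S)-3-hydroxy-4-[(4-methoxybenzyl)oxy]hex-5-en-2-yl}-2-methylfuran-3(2H)-one | C=C[C@H](OCc1ccc(OC)cc1)[C@@H](O)[C@H](C)C1=CC(=O)[C@@](C)(CC(OC)OC)O1 | intermediate
19 | (2S,3S,4S)-2-[(5R)-5-(2,2-dimethoxyethyl)-5-methyl-4-oxo-4,5-dihydrofuran-2-yl]-4-[(4-methoxybenzyl)oxy]hex-5-en-3-yl 2-(bromomethyl)acrylate | C=C[C@H](OCc1ccc(OC)cc1)[C@@H](OC(=O)C(=C)CBr)[C@H](C)C1=CC(=O)[C@@](C)(CC(OC)OC)O1 | intermediate
20 | (5S,6S)-3-(bromomethyl)-6-{(1S)-1-[(5R)-5-(2,2-dimethoxyethyl)-5-methyl-4-oxo-4,5-dihydrofuran-2-yl]ethyl}-5-[(4-methoxybenzyl)oxy]-5,6-dihydro-2H-pyran-2-one | O=C1O[C@@H]([C@H](C)C2=CC(=O)[C@@](C)(CC(OC)OC)O2)[C@@H](OCc2ccc(OC)cc2)C=C1CBr | intermediate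
21 | 5-hydroxy analogue of 20 (PMB removed; 5S,6S) | O=C1O[C@@H]([C@H](C)C2=CC(=O)[C@@](C)(CC(OC)OC)O2)[C@@H](O)C=C1CBr | intermediate
22 | (5S,6S)-6-{(1S)-1-[(5R)-5-(2,2-dimethoxyethyl)-5-methyl-4-oxo-4,5-dihydrofuran-2-yl]ethyl}-5-hydroxy-3-[(4,4,5,5-tetramethyl-1,3,2-dioxaborolan-2-yl)methyl]-5,6-dihydro-2H-pyran-2-one | O=C1O[C@@H]([C@H](C)C2=CC(=O)[C@@](C)(CC(OC)OC)O2)[C@@H](O)C=C1CB3OC(C)(C)C(C)(C)O3 | intermediate
23 | 5-O-methacrylate of 22 | O=C1O[C@@H]([C@H](C)C2=CC(=O)[C@@](C)(CC(OC)OC)O2)[C@@H](OC(=O)C(C)=C)C=C1CB3OC(C)(C)C(C)(C)O3 | intermediate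
24 | aldehyde from 23 (dimethyl acetal hydrolysed to CH2CHO) | O=C1O[C@@H]([C@H](C)C2=CC(=O)[C@@](C)(CC=O)O2)[C@@H](OC(=O)C(C)=C)C=C1CB3OC(C)(C)C(C)(C)O3 | intermediate
25 | (4S,5S,6S,7R,8S,10R)-6-methacryloyloxy-1-oxo-8-(pinacolboryloxy)-3,10-epoxygermacra-2,11(13)-dien-12,5-olide (bridged six-membered lactone) | C=C(C)C(=O)O[C@@H]1[C@@H](OC(=O)C3=C)[C@H](C)C2=CC(=O)[C@@](C)(C[C@H](OB4OC(C)(C)C(C)(C)O4)[C@H]13)O2 | intermediate
26 | (4S,5S,6S,7R,8S,10R)-8-hydroxy-6-methacryloyloxy-1-oxo-3,10-epoxygermacra-2,11(13)-dien-12,5-olide (bridged six-membered lactone) | C=C(C)C(=O)O[C@@H]1[C@@H](OC(=O)C3=C)[C@H](C)C2=CC(=O)[C@@](C)(C[C@H](O)[C@H]13)O2 | intermediate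
27 | (4S,5S,6S,7R,8S,10R)-5-hydroxy-6-methacryloyloxy-1-oxo-3,10-epoxygermacra-2,11(13)-dien-12,8-olide (CNP0195404.1) | C=C(C)C(=O)O[C@@H]1[C@@H](O)[C@H](C)C2=CC(=O)[C@@](C)(C[C@@H]3OC(=O)C(=C)[C@@H]13)O2 | target

## Step count and risks

Total steps: 15. Longest linear sequence: 13 (steps 1–6 and 9–15); steps 7–8 form the second branch.

**Risk 1, step 15 (the double ring closure).** The medium ring may not close, or C8 may form with the wrong configuration if the chair transition state is not followed. The fallback sets out from 21 and comes back at 27, using an open-transition-state Hosomi–Sakurai allylation instead of the closed allylboration. Bromide 21 is silylated with Me3SiSiMe3 and catalytic Pd2(dba)3 to give the allylsilane alcohol F1. Acylation with methacrylic anhydride gives the allylsilane methacrylate F2. Acetal hydrolysis with LiBF4 in wet MeCN gives the allylsilane aldehyde F3, which can be isolated because the silane is inert without a Lewis acid. BF3·OEt2 in CH2Cl2 at −78 °C then closes the carbocycle through C7, and warming with catalytic camphorsulfonic acid completes translactonization to 27.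

**Risk 2, step 9 (aldol selectivity and the sensitive aldehyde 16).** If the 4,5- or 5,6-selectivity is poor, the fallback sets out from 16 and 7 and comes back at 18, setting C4/C5 by a reagent-controlled allenylmetal addition and building the furanone afterwards. Aldehyde 16 is treated with MgBr2·OEt2 and the matched enantiomer of tributyl(buta-1,2-dienyl)stannane (Marshall chelation-controlled syn,syn propargylation) to give the homopropargylic alcohol F4. Its dianion (2.2 equiv n-BuLi) is added to dioxolanone 7 to give the dihydroxy ynone F5, and Ph3PAuCl/AgOTf cyclization of F5 gives 18.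

**Risk 3, step 13 (allylic borylation; possible allyl–allyl coupling or protodeboronation).** The fallback sets out from 20 and comes back at 27, using the bromide directly in a Nozaki–Hiyama–Kishi allylation while C6 still carries the PMB ether, which is not a leaving group. Acetal hydrolysis of 20 (LiBF4, wet MeCN) gives the bromo aldehyde F6. CrCl2 in THF at high dilution effects allylation and translactonization to the 6-O-PMB hydroxy lactone F7. TESOTf/2,6-lutidine gives the 5-O-triethylsilyl ether F8, DDQ gives the 6-hydroxy compound F9, methacrylic anhydride/DMAP gives the silyl-protected target F10, and HF·pyridine gives 27.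

## Further compounds

F1 | step 15 | (5S,6S)-6-{(1S)-1-[(5R)-5-(2,2-dimethoxyethyl)-5-methyl-4-oxo-4,5-dihydrofuran-2-yl]ethyl}-5-hydroxy-3-[(trimethylsilyl)methyl]-5,6-dihydro-2H-pyran-2-one | O=C1O[C@@H]([C@H](C)C2=CC(=O)[C@@](C)(CC(OC)OC)O2)[C@@H](O)C=C1C[Si](C)(C)C
F2 | step 15 | 5-O-methacrylate of F1 | O=C1O[C@@H]([C@H](C)C2=CC(=O)[C@@](C)(CC(OC)OC)O2)[C@@H](OC(=O)C(C)=C)C=C1C[Si](C)(C)C
F3 | step 15 | aldehyde from F2 (dimethyl acetal hydrolysed to CH2CHO) | O=C1O[C@@H]([C@H](C)C2=CC(=O)[C@@](C)(CC=O)O2)[C@@H](OC(=O)C(C)=C)C=C1C[Si](C)(C)C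
F4 | step 9 | (3R,4S,5S)-5-[(4-methoxybenzyl)oxy]-3-methylhept-6-en-1-yn-4-ol | C=C[C@H](OCc1ccc(OC)cc1)[C@@H](O)[C@H](C)C#C
F5 | step 9 | (3R,7R,8S,9S)-3,8-dihydroxy-1,1-dimethoxy-9-[(4-methoxybenzyl)oxy]-3,7-dimethylundec-10-en-5-yn-4-one | C=C[C@H](OCc1ccc(OC)cc1)[C@@H](O)[C@H](C)C#CC(=O)[C@](C)(O)CC(OC)OC
F6 | step 13 | aldehyde from 20 (dimethyl acetal hydrolysed to CH2CHO) | O=C1O[C@@H]([C@H](C)C2=CC(=O)[C@@](C)(CC=O)O2)[C@@H](OCc2ccc(OC)cc2)C=C1CBr
F7 | step 13 | 6-O-(4-methoxybenzyl) ether of the 6-de(methacryloyl) target (C5–OH free) | COc1ccc(CO[C@@H]2[C@@H](O)[C@H](C)C3=CC(=O)[C@@](C)(C[C@@H]4OC(=O)C(=C)[C@@H]24)O3)cc1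
F8 | step 13 | 5-O-triethylsilyl ether of F7 | COc1ccc(CO[C@@H]2[C@@H](O[Si](CC)(CC)CC)[C@H](C)C3=CC(=O)[C@@](C)(C[C@@H]4OC(=O)C(=C)[C@@H]24)O3)cc1
F9 | step 13 | 5-O-triethylsilyl-6-hydroxy compound (PMB removed from F8) | O[C@@H]1[C@@H](O[Si](CC)(CC)CC)[C@H](C)C2=CC(=O)[C@@](C)(C[C@@H]3OC(=O)C(=C)[C@@H]13)O2
F10 | step 13 | 5-O-triethylsilyl ether of target 27 | C=C(C)C(=O)O[C@@H]1[C@@H](O[Si](CC)(CC)CC)[C@H](C)C2=CC(=O)[C@@](C)(C[C@@H]3OC(=O)C(=C)[C@@H]13)O2
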